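The route rests on cutting the bond between C6 of the chromene benzene ring and the ketone carbon of the side chain. The key step forges it by acylating the C6 aryllithium, made from 6-bromo-7-methoxy-2,2-dimethyl-2H-chromene, with the Weinreb amide of (S)-4-hydroxyphenyllactic acid, used unprotected as its dimagnesium alkoxide–phenoxide. It exploits the hydroxyl on the carbon next to the ketone carbon: as a magnesium alkoxide it chelates the amide carbonyl and makes the adjacent C–H non-acidic, while the bromine at C6, ortho to the C7 methoxy group and para to the ring oxygen O1, fixes the site. One operation gives the complete, unprotected target with the chiral-pool stereocenter untouched.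

Key step: step 4

Remark: compound 7 is taken as a commercial chiral-pool acid; its S configuration is the one the target requires (OH > C=O > CH2Ar > H).

Step 1
Reactants: 1 4-bromo-3-methoxyphenol; 2 3-chloro-3-methylbut-1-yne
Product: 3 1-bromo-2-methoxy-4-[(2-methylbut-3-yn-2-yl)oxy]benzene
Conditions: K2CO3, KI, CuI (cat.), acetone, reflux
Reagents that add atoms: none
Why: Copper-assisted O-alkylation of the potassium phenoxide by the tertiary propargylic chloride (an SN1-like substitution via the copper acetylide) is the standard entry to aryl 1,1-dimethylpropargyl ethers; no stereocenter is formed.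

Step 2
Reactants: 3 1-bromo-2-methoxy-4-[(2-methylbut-3-yn-2-yl)oxy]benzene
Product: 6 6-bromo-7-methoxy-2,2-dimethyl-2H-chromene, via allenylphenol 4 (not isolated), via quinone methide 5 (not isolated)
Conditions: PhNEt2, 190 °C
Reagents that add atoms: none
Why: Aromatic propargyl Claisen rearrangement to the free ortho carbon para to the methoxy group, enolization to 4, 1,5-hydrogen shift to ortho-quinone methide 5 and 6π-oxa-electrocyclization should close the pyran ring, the other ortho carbon lying between two oxygens and being shielded by the methoxy methyl group that the neighbouring bromine turns toward it; no stereocenter is formed.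

Step 3
Reactants: 7 (2S)-2-hydroxy-3-(4-hydroxyphenyl)propanoic acid; 8 N,O-dimethylhydroxylamine hydrochloride
Product: 9 (2S)-2-hydroxy-3-(4-hydroxyphenyl)-N-methoxy-N-methylpropanamide
Conditions: EDC·HCl (N-(3-dimethylaminopropyl)-N′-ethylcarbodiimide hydrochloride), HOBt (1-hydroxybenzotriazole), N-methylmorpholine, DMF, 0 °C to rt
Reagents that add atoms: none
Why: Carbodiimide/HOBt amide coupling in which the amine should outcompete the phenol and the secondary alcohol for the active ester; an alpha-hydroxy acid has no oxazolone pathway, so the S center of 7 is carried over unchanged.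

Step 4
Reactants: 6 6-bromo-7-methoxy-2,2-dimethyl-2H-chromene; 9 (2S)-2-hydroxy-3-(4-hydroxyphenyl)-N-methoxy-N-methylpropanamide
Product: 13 Lespeflorin C7, (2S)-2-hydroxy-3-(4-hydroxyphenyl)-1-(7-methoxy-2,2-dimethyl-2H-chromen-6-yl)propan-1-one, via aryllithium 10 (not isolated), via dimagnesium salt 11 (not isolated), via tetrahedral adduct 12 (not isolated)
Conditions: 6, n-BuLi, THF, −78 °C; separately 9, t-BuMgCl (2.0 equiv), THF, −20 °C; combine at −78 °C, warm to −20 °C; cold 1 M HCl to pH 5
Reagents that add atoms: none
Why: Bromine–lithium exchange on 6 at −78 °C should give aryllithium 10 at C6 faster than n-BuLi can add to the C3=C4 double bond, while t-BuMgCl, too hindered to add to the amide, converts both hydroxyls of 9 into the dimagnesium salt 11; 10 then adds to the chelated amide carbonyl of 11 to give the tetrahedral adduct 12, which should not expel the N-methoxy-N-methylamide at low temperature and collapses to the ketone only on the cold acidic quench. The closest known reaction type is the Weinreb ketone synthesis, in the variant in which an unprotected alpha-hydroxy Weinreb amide is deprotonated first and then acylates an organometallic reagent. No ring is closed. No new stereocenter appears in the product (the hemiaminal carbon of 12 is transient): the S center comes from 7 and should be kept because its C–H, flanked by a magnesium alkoxide in 11 and by two alkoxides in 12, is not acidic, and the free alpha-hydroxy ketone is released only at pH near 5. The step needs mono-addition, secured by the stability of 12, and site selectivity for C6 over C8 (where a direct lithiation between the two oxygens would go), secured by the position of the bromine.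

Compound list
1 | 4-bromo-3-methoxyphenol | COc1cc(O)ccc1Br | starting material
2 | 3-chloro-3-methylbut-1-yne | C#CC(C)(C)Cl | starting material
3 | 1-bromo-2-methoxy-4-[(2-methylbut-3-yn-2-yl)oxy]benzene | COc1cc(OC(C)(C)C#C)ccc1Br | intermediate
4 | 4-bromo-5-methoxy-2-(3-methylbuta-1,2-dien-1-yl)phenol | COc1cc(O)c(C=C=C(C)C)cc1Br | intermediate (not isolated)
5 | 4-bromo-3-methoxy-6-(3-methylbut-2-en-1-ylidene)cyclohexa-2,4-dien-1-one | COC1=CC(=O)C(=CC=C(C)C)C=C1Br | intermediate (not isolated)
6 | 6-bromo-7-methoxy-2,2-dimethyl-2H-chromene | COc1cc2OC(C)(C)C=Cc2cc1Br | intermediate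
7 | (2S)-2-hydroxy-3-(4-hydroxyphenyl)propanoic acid | OC(=O)[C@@H](O)Cc1ccc(O)cc1 | starting material
8 | N,O-dimethylhydroxylamine hydrochloride | CNOC.Cl | starting material
9 | (2S)-2-hydroxy-3-(4-hydroxyphenyl)-N-methoxy-N-methylpropanamide | CON(C)C(=O)[C@@H](O)Cc1ccc(O)cc1 | intermediate
10 | (7-methoxy-2,2-dimethyl-2H-chromen-6-yl)lithium | [Li]c1cc2C=CC(C)(C)Oc2cc1OC | intermediate (not isolated)
11 | bis(chloromagnesium) alkoxide–phenoxide of 9, (2S) | CON(C)C(=O)[C@@H](O[Mg]Cl)Cc1ccc(O[Mg]Cl)cc1 | intermediate (not isolated)
12 | lithium/bis(chloromagnesium) salt of (2S)-1-(7-methoxy-2,2-dimethyl-2H-chromen-6-yl)-1-[methoxy(methyl)amino]-3-(4-hydroxyphenyl)propane-1,2-diol, C1 unassigned | COc1cc2OC(C)(C)C=Cc2cc1C(O[Li])(N(C)OC)[C@@H](O[Mg]Cl)Cc1ccc(O[Mg]Cl)cc1 | intermediate (not isolated)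
13 | Lespeflorin C7, (2S)-2-hydroxy-3-(4-hydroxyphenyl)-1-(7-methoxy-2,2-dimethyl-2H-chromen-6-yl)propan-1-one | COc1cc2c(cc1C(=O)[C@@H](O)Cc1ccc(O)cc1)C=CC(C)(C)O2 | target

Total step count: 4
Longest linear sequence: 3 steps (steps 1, 2 and 4, from compound 1)

Steps most likely to fail

Step 4. The dimagnesium salt may aggregate or precipitate, so that addition stays incomplete and the aryllithium is lost to proton transfer on warming. Some configuration may also be lost if the released ketone meets base at the quench. Fallback: setting out from 9, both hydroxyls would be silylated (TBSCl, imidazole, DMF) to (2S)-2-[(tert-butyldimethylsilyl)oxy]-3-{4-[(tert-butyldimethylsilyl)oxy]phenyl}-N-methoxy-N-methylpropanamide F1. Aryllithium 10 (from 6, n-BuLi, THF, −78 °C) should add to this fully soluble, neutral amide to give the bis-silyl ketone (2S)-2-[(tert-butyldimethylsilyl)oxy]-3-{4-[(tert-butyldimethylsilyl)oxy]phenyl}-1-(7-methoxy-2,2-dimethyl-2H-chromen-6-yl)propan-1-one F2. HF·pyridine in THF/pyridine at 0 °C should then remove both silyl groups without base, returning to the route at 13.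

Step 2. The Claisen rearrangement may go in part to the ortho carbon between the two oxygens and give the regioisomeric 5-methoxychromene, and the ether may decompose at the high temperature. Fallback: setting out from 1, acylation–oxa-Michael annulation with 3-methylbut-2-enoic acid in MeSO3H/P2O5 at 70 °C should acylate the ring carbon ortho to the hydroxyl and para to the methoxy group and close the ring to 6-bromo-7-methoxy-2,2-dimethylchroman-4-one F3. NaBH4 in MeOH should reduce it to racemic 6-bromo-7-methoxy-2,2-dimethylchroman-4-ol F4, and TsOH (cat.) in toluene at 80 °C should dehydrate this, returning to the route at 6. This path also avoids step 1.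

Step 3. The activated acid may acylate the free hydroxyls of another molecule and form oligoesters, and the polar amide may be lost to the aqueous phase on work-up. Fallback: setting out from 7, Fischer esterification (MeOH, H2SO4 cat., reflux) should give methyl (2S)-2-hydroxy-3-(4-hydroxyphenyl)propanoate F5. Aminolysis with the chloromagnesium amide made from 8 and i-PrMgCl (excess, THF, −20 °C) involves no activated acyl species and should return to the route at 9.

Further compounds
F1 | step 4 | (2S)-2-[(tert-butyldimethylsilyl)oxy]-3-{4-[(tert-butyldimethylsilyl)oxy]phenyl}-N-methoxy-N-methylpropanamide | CON(C)C(=O)[C@@H](O[Si](C)(C)C(C)(C)C)Cc1ccc(O[Si](C)(C)C(C)(C)C)cc1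
F2 | step 4 | (2S)-2-[(tert-butyldimethylsilyl)oxy]-3-{4-[(tert-butyldimethylsilyl)oxy]phenyl}-1-(7-methoxy-2,2-dimethyl-2H-chromen-6-yl)propan-1-one | COc1cc2c(cc1C(=O)[C@@H](O[Si](C)(C)C(C)(C)C)Cc1ccc(O[Si](C)(C)C(C)(C)C)cc1)C=CC(C)(C)O2
F3 | step 2 | 6-bromo-7-methoxy-2,2-dimethylchroman-4-one | COc1cc2OC(C)(C)CC(=O)c2cc1Br
F4 | step 2 | 6-bromo-7-methoxy-2,2-dimethylchroman-4-ol (racemic) | COc1cc2OC(C)(C)CC(O)c2cc1Br
F5 | step 3 | methyl (2S)-2-hydroxy-3-(4-hydroxyphenyl)propanoate | COC(=O)[C@@H](O)Cc1ccc(O)cc1
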